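**Retrosynthetic overview**
1. Ring A (enoate ε-lactone) is closed last by RCM of a C4–O acrylate with the C10 vinyl group; C4–OH comes from Markovnikov hydration of the isopropenyl group.
2. γ-Lactone and C18: iodolactonisation of the C17 ester onto a C15 vinyl carbinol; C13=CH2 by ketone methylenation.
3. Ring D / bicyclo[3.2.1] bridge (C12–C16–C15–C14): dianion alkylation at C12, then intramolecular acylation of C14.
4. Ring C, key C8–C14 bond: photoredox radical-cation hydroalkylation of the tetrasubstituted C8=C9 alkene by a β-keto ester (new step).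
5. Ring B, both its methyls, C4 and the C5 stereocentre are (S)-carvone (α′-methylation, α′-vinylation, enol triflate, Negishi, Claisen); ring order B (bought) → C → D → γ-lactone → A.

Assumption: atoms are labelled C1=C2–C3(=O)–O–C4(CH3)2–C5H; ring B = C5–C10; ring C = C8, C9, C11–C14 (C13 bears =CH2); bridge C15(OH)–C16H2; C17 = γ-lactone C=O; C18 = O–CH(CH3); the C12/C14 centres of 8–12 (epimers or enol forms) are left undefined because step 7 fixes them.

Step 1
Reactants: 1 (S)-(+)-carvone
Product: 3 6-methylcarvone (C6 epimers), via lithium dienolate 2 (not isolated)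
Conditions: LDA (1.05 equiv), THF, −78 °C; MeI, −78→0 °C
Reagents that add atoms: iodomethane (CI)
Why: Kinetic α′-deprotonation gives the cross-conjugated dienolate and enolate C-alkylation installs the future C10 methyl, the new centre being re-enolised in step 2 so its configuration is irrelevant.

Step 2
Reactants: 3 6-methylcarvone
Product: 5 (5R,6R)-6-ethenyl-2,6-dimethyl-5-(prop-1-en-2-yl)cyclohex-2-en-1-one, via lithium dienolate 4 (not isolated)
Conditions: LiHMDS (1.2 equiv), THF, −78→0 °C; vinyl bromide (3 equiv), Pd2(dba)3 (2.5 mol%), QPhos (6 mol%), toluene, 50 °C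
Reagents that add atoms: vinyl bromide (C=CBr)
Why: Pd-catalysed ketone-enolate α-vinylation (Buchwald–Hartwig-type enolate coupling) builds the C10 quaternary centre, the vinyl group entering anti to the neighbouring isopropenyl group so that the carvone stereocentre controls C10.

Step 3
Reactants: 5 vinyl enone
Product: 7 (5R,6R)-6-ethenyl-2,6-dimethyl-5-(prop-1-en-2-yl)cyclohex-1-en-1-yl trifluoromethanesulfonate, via lithium enolate 6 (not isolated)
Conditions: L-Selectride (1.05 equiv), THF, −78 °C; PhNTf2 (1.2 equiv), −78→0 °C; aq. NaHCO3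
Reagents that add atoms: N-phenyl-bis(trifluoromethanesulfonimide) (O=S(=O)(C(F)(F)F)N(c1ccccc1)S(=O)(=O)C(F)(F)F)
Why: L-Selectride conjugate reduction of the β-unsubstituted enone gives a single enolate regioisomer (C10 is quaternary), which is trapped as the enol triflate.

Step 4
Reactants: 7 enol triflate
Product: 8 methyl 3-[(5R,6R)-6-ethenyl-2,6-dimethyl-5-(prop-1-en-2-yl)cyclohex-1-en-1-yl]-2-methylpropanoate
Conditions: racemic (3-methoxy-2-methyl-3-oxopropyl)zinc bromide (1.5 equiv, 0.5 M in THF), Pd(OAc)2 (5 mol%), SPhos (10 mol%), THF/NMP, 60 °C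
Reagents that add atoms: (3-methoxy-2-methyl-3-oxopropyl)zinc bromide (COC(=O)C(C)C[Zn]Br)
Why: Negishi sp2–sp3 cross-coupling of the hindered alkenyl triflate with an ester-bearing alkylzinc forms C9–C11 and the tetrasubstituted C8=C9 alkene.

Step 5
Reactants: 8 methyl ester
Product: 9 tert-butyl 5-[(5R,6R)-6-ethenyl-2,6-dimethyl-5-(prop-1-en-2-yl)cyclohex-1-en-1-yl]-4-methyl-3-oxopentanoate
Conditions: tert-butyl acetate (3 equiv), LDA (3 equiv), THF, −78 °C; add 8, −78→−30 °C; aq. NH4Cl
Reagents that add atoms: tert-butyl acetate (CC(=O)OC(C)(C)C)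
Why: Crossed Claisen condensation with excess lithium tert-butyl acetate enolate is driven by deprotonation of the β-keto ester product.

Step 6
Reactants: 9 β-keto ester
Product: 10 tert-butyl 5-ethenyl-3,5,8a-trimethyl-2-oxo-6-(prop-1-en-2-yl)decahydronaphthalene-1-carboxylate (trans-fused; 4a-H anti to both angular methyls)
Conditions: 9-mesityl-3,6-di-tert-butyl-10-phenylacridinium BF4 (5 mol%), PhSH (20 mol%), 2,6-lutidine (10 mol%), DCE/TFE 4:1, 450 nm LEDs, rt, N2
Reagents that add atoms: none
Why: Proposed new method: the excited acridinium (E* about +2.0 V) oxidises only the tetrasubstituted C8=C9 alkene (about +1.6 V) to its radical cation, the enol carbon C14 attacks C8 through a six-membered chair on the face anti to the axial C10 methyl, and the tertiary C9 radical takes H from thiophenol on the same open face (C9–H trans to both angular methyls) with thiyl/acridine-radical turnover; the closest known chemistry is acridinium-catalysed anti-Markovnikov alkene hydrofunctionalisation with O/N nucleophiles and anodic olefin coupling, whereas capture of an unactivated alkene radical cation by a 1,3-dicarbonyl carbon to make a ring and a quaternary centre has not been shown.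

Step 7
Reactants: 10 ring B/C β-keto ester
Product: 13 bridged 13,15-dione tert-butyl ester, via dilithium dianion 11 (not isolated), via Weinreb amide 12 (not isolated)
Conditions: LDA (2.3 equiv), THF, −78→0 °C; BrCH2C(O)N(OMe)Me (1.1 equiv), −78 °C→rt; aq. NH4Cl
Reagents that add atoms: 2-bromo-N-methoxy-N-methylacetamide (CON(C)C(=O)CBr)
Why: Weiler-type dianion γ-alkylation at C12 occurs axially on the face of C9–H and the remaining C14 enolate is then acylated intramolecularly by the Weinreb amide (Claisen-type, chelated tetrahedral intermediate), so the two-carbon bridge can only close cis-diaxially and fixes C12 and C14.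

Step 8
Reactants: 13 bridged dione
Product: 14 C15 vinyl carbinol (vinyl exo and OH endo)
Conditions: CH2=CHMgBr (1.5 equiv), CeCl3 (1.6 equiv), THF, −78 °C; aq. NH4Cl at −78 °C
Reagents that add atoms: vinylmagnesium bromide (C=C[Mg]Br)
Why: Organocerium (Imamoto) 1,2-addition goes to the less hindered C15 ketone from the exo face of the bicyclo[3.2.1]octane, giving the endo tertiary alcohol, and the cold quench avoids retro-aldol.

Step 9
Reactants: 14 vinyl carbinol
Product: 15 iodomethyl γ-lactone
Conditions: I2 (3 equiv), MeCN, 0 °C→rt, dark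
Reagents that add atoms: iodine (II)
Why: 5-exo iodolactonisation of the tert-butyl ester onto the C15 vinyl group places CH2I cis to the allylic hydroxyl (hydroxyl-directed kinetic preference, also the thermodynamic preference trans to C16), which sets C18.

Step 10
Reactants: 15 iodomethyl lactone
Product: 16 13-oxo γ-lactone with C18 methyl
Conditions: Bu3SnH (1.3 equiv), AIBN (10 mol%), benzene, 80 °C
Reagents that add atoms: none
Why: Radical-chain hydrodeiodination (tin hydride reduction) turns CH2I into the C18 methyl group without touching the alkenes.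

Step 11
Reactants: 16 isopropenyl keto lactone
Product: 17 C4 tertiary alcohol
Conditions: Co(acac)2 (20 mol%), PhSiH3 (2.2 equiv), O2 (1 atm), THF/i-PrOH, 0 °C→rt
Reagents that add atoms: dioxygen (O=O)
Why: Mukaiyama hydration (metal-hydride H-atom transfer then O2 trapping) is Markovnikov and selects the 1,1-disubstituted isopropenyl group over the hindered monosubstituted vinyl group on quaternary C10.

Step 12
Reactants: 17 diol ketone
Product: 18 13-methylene diol
Conditions: Zn, CH2Br2, TiCl4, THF, 0 °C (pre-formed Lombardo reagent, excess); add 17 in CH2Cl2, 0 °C→rt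
Reagents that add atoms: dibromomethane (BrCBr)
Why: Takai–Lombardo methylenation is non-basic, so the retro-aldol-prone β-hydroxy ketone and the lactone survive while the non-enolisable bridging ketone is methylenated.

Step 13
Reactants: 18 diol
Product: 19 C4 acrylate
Conditions: acryloyl chloride (1.5 equiv), Et3N (2 equiv), DMAP (10 mol%), CH2Cl2, 0 °C→rt
Reagents that add atoms: acryloyl chloride (C=CC(=O)Cl)
Why: DMAP-catalysed O-acylation takes place at the side-chain dimethylcarbinol because the C15 hydroxyl is a far more hindered endo bridge alcohol.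

Step 14
Reactants: 19 acrylate
Product: 20 target
Conditions: Hoveyda–Grubbs II (10 mol%), 1,4-benzoquinone (20 mol%), toluene (2 mM), 80 °C
Reagents that add atoms: none
Why: Ring-closing metathesis between the acrylate and the C10 vinyl group closes the seven-membered Z-enoate lactone, the exocyclic methylene flanked by two quaternary carbons being inert.

**Compound list**
1 | (S)-(+)-carvone, (5S)-2-methyl-5-(prop-1-en-2-yl)cyclohex-2-en-1-one | C=C(C)[C@@H]1CC(=O)C(C)=CC1 | starting material
2 | lithium cross-conjugated dienolate of 1 | C=C(C)[C@@H]1C=C(O[Li])C(C)=CC1 | intermediate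
3 | 6-methylcarvone, (5S)-2,6-dimethyl-5-(prop-1-en-2-yl)cyclohex-2-en-1-one, C6 epimers (mainly trans) | C=C(C)[C@@H]1C(C)C(=O)C(C)=CC1 | intermediate
4 | lithium dienolate of 3 | C=C(C)[C@@H]1C(C)=C(O[Li])C(C)=CC1 | intermediate
5 | (5R,6R)-6-ethenyl-2,6-dimethyl-5-(prop-1-en-2-yl)cyclohex-2-en-1-one (vinyl trans to isopropenyl) | C=C(C)[C@@H]1[C@@](C)(C=C)C(=O)C(C)=CC1 | intermediate
6 | lithium enolate from 1,4-reduction of 5 | C=C(C)[C@@H]1[C@@](C)(C=C)C(O[Li])=C(C)CC1 | intermediate
7 | (5R,6R)-6-ethenyl-2,6-dimethyl-5-(prop-1-en-2-yl)cyclohex-1-en-1-yl trifluoromethanesulfonate | C=C(C)[C@@H]1[C@@](C)(C=C)C(OS(=O)(=O)C(F)(F)F)=C(C)CC1 | intermediate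
8 | methyl 3-[(5R,6R)-6-ethenyl-2,6-dimethyl-5-(prop-1-en-2-yl)cyclohex-1-en-1-yl]-2-methylpropanoate (C2 epimers) | C=C(C)[C@@H]1[C@@](C)(C=C)C(CC(C)C(=O)OC)=C(C)CC1 | intermediate
9 | tert-butyl 5-[(5R,6R)-6-ethenyl-2,6-dimethyl-5-(prop-1-en-2-yl)cyclohex-1-en-1-yl]-4-methyl-3-oxopentanoate (C4 epimers) | C=C(C)[C@@H]1[C@@](C)(C=C)C(CC(C)C(=O)CC(=O)OC(C)(C)C)=C(C)CC1 | intermediate
10 | tert-butyl 5-ethenyl-3,5,8a-trimethyl-2-oxo-6-(prop-1-en-2-yl)decahydronaphthalene-1-carboxylate; trans-fused; 4a-H, 6-H and 5-vinyl on one face, 5-CH3, 8a-CH3 and 6-isopropenyl on the other; C1/C3 undefined | C=C(C)[C@@H]1[C@@](C)(C=C)[C@@H]2CC(C)C(=O)C(C(=O)OC(C)(C)C)[C@@]2(C)CC1 | intermediate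
11 | dilithium dienolate (dianion) of 10 | C=C(C)[C@@H]1[C@@](C)(C=C)[C@@H]2CC(C)=C(O[Li])C(=C(O[Li])OC(C)(C)C)[C@@]2(C)CC1 | intermediate
12 | C12-alkylated Weinreb amide of 10 (new CH2C(O)N(OMe)Me arm axial, cis to C9-H; C12 methyl equatorial) | C=C(C)[C@@H]1[C@@](C)(C=C)[C@@H]2C[C@@](C)(CC(=O)N(C)OC)C(=O)C(C(=O)OC(C)(C)C)[C@@]2(C)CC1 | intermediate
13 | bridged 13,15-dione tert-butyl ester (bicyclo[3.2.1]octane-6,8-dione on ring B; C16–C15 bridge on the face of C9-H; C17 ester on C14) | C=C(C)[C@@H]1[C@@](C)(C=C)[C@@H]2C[C@@]3(C)CC(=O)[C@](C(=O)OC(C)(C)C)(C3=O)[C@@]2(C)CC1 | intermediate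
14 | C15 vinyl carbinol of 13 (vinyl exo, OH endo; C13 ketone and tert-butyl ester kept) | C=C(C)[C@@H]1[C@@](C)(C=C)[C@@H]2C[C@@]3(C)C[C@](O)(C=C)[C@](C(=O)OC(C)(C)C)(C3=O)[C@@]2(C)CC1 | intermediate
15 | iodomethyl γ-lactone (C17–O–C18; CH2I cis to C15-OH) | C=C(C)[C@@H]1[C@@](C)(C=C)[C@@H]2C[C@@]3(C)C[C@]4(O)[C@@H](CI)OC(=O)[C@@]4(C3=O)[C@@]2(C)CC1 | intermediate
16 | 13-oxo γ-lactone with C18 methyl, isopropenyl on C5 and vinyl on C10 | C=C(C)[C@@H]1[C@@](C)(C=C)[C@@H]2C[C@@]3(C)C[C@]4(O)[C@@H](C)OC(=O)[C@@]4(C3=O)[C@@]2(C)CC1 | intermediate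
17 | C4 tertiary alcohol of 16 (C4-OH, C15-OH, C13 ketone) | CC(C)(O)[C@@H]1[C@@](C)(C=C)[C@@H]2C[C@@]3(C)C[C@]4(O)[C@@H](C)OC(=O)[C@@]4(C3=O)[C@@]2(C)CC1 | intermediate
18 | 13-methylene diol (C13=CH2, C4-OH, C15-OH) | CC(C)(O)[C@@H]1[C@@](C)(C=C)[C@@H]2C[C@@]3(C)C[C@]4(O)[C@@H](C)OC(=O)[C@@]4(C3=C)[C@@]2(C)CC1 | intermediate
19 | C4 acrylate of 18 | C=CC(=O)OC(C)(C)[C@@H]1[C@@](C)(C=C)[C@@H]2C[C@@]3(C)C[C@]4(O)[C@@H](C)OC(=O)[C@@]4(C3=C)[C@@]2(C)CC1 | intermediate
20 | target | C=C1[C@@]2(C)C[C@H]3[C@]4(C)C=CC(=O)OC(C)(C)[C@H]4CC[C@]3(C)[C@@]13C(=O)O[C@H](C)[C@@]3(O)C2 | target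

**Step count:** 14 steps in total; longest linear sequence 14 steps from (S)-carvone. All stereocentres derive from the single carvone centre.

**Three steps most likely to fail**

Step 6 (new photochemical ring closure). The risks are O-attack instead of C-attack by the enol, spiro 5-exo attack at C9, and poor turnover. The fallback sets out from 9 and comes back at 10. The sodium enolate of 9 (NaH, THF, −78 °C) is brominated with NBS to the α-bromo-β-keto ester F1. Slow addition of Bu3SnH/AIBN in benzene at 80 °C then generates the electrophilic C14 radical, which adds 6-endo to C8 of the tetrasubstituted alkene. The tertiary C9 radical is reduced by tin hydride on the open face, giving 10. This is the known tin-hydride radical cyclisation of α-halo-1,3-dicarbonyls, with the radical on the dicarbonyl carbon instead of a radical cation on the alkene.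

Step 7 (alkylation and acylation in one flask). The risk is that the hindered C14 enolate does not acylate to the strained dione. The fallback sets out from 10 and comes back at 13. The dianion alkylation is run at −78 °C and quenched so that Weinreb amide 12 is isolated. NaH masks the keto ester as its enolate while DIBAL-H (THF, −78 °C) reduces the amide to the aldehyde F2. DBU in CH2Cl2 then closes the bridge by intramolecular aldol addition of C14 to the aldehyde, giving the bridged β-hydroxy ketone F3 (C15 epimers). Dess–Martin oxidation gives 13. Ring closure is thus an aldol/oxidation sequence rather than an acylation.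

Step 12 (methylenation of the doubly neopentyl bridging ketone next to a β-hydroxyl). The risks are no reaction or retro-aldol. The fallback sets out from 17 and comes back at 18. Excess (trimethylsilyl)methyllithium with CeCl3 (THF, −78 °C) adds to the C13 ketone to give the β-hydroxysilane F4. HF·pyridine then effects acidic Peterson elimination to 18. This is a 1,2-addition/elimination route rather than a carbonyl-olefination reagent.

**Further compounds**
F1 | step 6 | tert-butyl 2-bromo-5-[(5R,6R)-6-ethenyl-2,6-dimethyl-5-(prop-1-en-2-yl)cyclohex-1-en-1-yl]-4-methyl-3-oxopentanoate | C=C(C)[C@@H]1[C@@](C)(C=C)C(CC(C)C(=O)C(Br)C(=O)OC(C)(C)C)=C(C)CC1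
F2 | step 7 | C12 2-oxoethyl (aldehyde) analogue of 12 | C=C(C)[C@@H]1[C@@](C)(C=C)[C@@H]2C[C@@](C)(CC=O)C(=O)C(C(=O)OC(C)(C)C)[C@@]2(C)CC1
F3 | step 7 | bridged 15-hydroxy-13-ketone tert-butyl ester (C15 epimers) | C=C(C)[C@@H]1[C@@](C)(C=C)[C@@H]2C[C@@]3(C)CC(O)[C@](C(=O)OC(C)(C)C)(C3=O)[C@@]2(C)CC1
F4 | step 12 | C13 hydroxy (trimethylsilyl)methyl adduct of 17 | CC(C)(O)[C@@H]1[C@@](C)(C=C)[C@@H]2C[C@@]3(C)C[C@]4(O)[C@@H](C)OC(=O)[C@@]4(C3(O)C[Si](C)(C)C)[C@@]2(C)CC1
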